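**Retrosynthetic overview**

1. Feature: the target is a 5-alkylresorcinol whose side chain C1' (benzylic) to C17' (methyl), with Z alkenes at C8'=C9' and C11'=C12', is atom for atom C2–C18 of linoleic acid; only the C16' hydroxyl (S) and the C1'–aryl bond are missing.
2. Last disconnection: the three O–Si bonds (global desilylation of the two phenols and the C16' alcohol).
3. C1'–C(aryl) bond: decarboxylative arylation of the N-acyloxyphthalimide of the hydroxylated acid (C1 of the acid leaves as CO2) with the diarylzinc made from silylated 5-bromoresorcinol.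
4. C16'–O bond (first forward step): enzymatic, S-selective hydroxylation of the C17–H bond of linoleic acid, which sets the only stereocentre.
5. No ring is formed at any stage; the only ring, the resorcinol benzene ring, is purchased.

Key step: step 1

Assumption: a hydroxylase variant with C17 and S selectivity can be obtained by screening and directed evolution, and the regio- and enantiopurity of 2 are verified (chiral HPLC) before it is carried on.

**Route**

Step 1
Reactants: 1 linoleic acid [(9Z,12Z)-octadeca-9,12-dienoic acid]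
Product: 2 (9Z,12Z,17S)-17-hydroxyoctadeca-9,12-dienoic acid
Conditions: 1 (K salt), engineered CYP52-family ω-1 fatty-acid hydroxylase with its NADPH–cytochrome P450 reductase (yeast microsomes), NADP+ (cat.), D-glucose, glucose dehydrogenase, catalase, air (O2), KPi buffer pH 7.5, 2% DMSO, 28 °C; then pH 3, EtOAc; SiO2
Reagents that add atoms: dioxygen, O=O
Why: Proposed new method: the thiolate-ligated heme, reduced by NADPH through the reductase, binds O2 and forms the ferryl porphyrin radical cation (formally tetravalent iron-oxo), which abstracts a hydrogen atom from C17 of the carboxylate-anchored, extended chain and returns the hydroxyl to the C17 radical by rebound, so that the C17–O bond (C16'–O of the target) forms with retention. The closest known reaction type is the subterminal (ω-1 to ω-3) hydroxylation of long-chain fatty acids by cytochrome P450 enzymes such as CYP102A1 variants and the ω-1 hydroxylation of C18 acids by fungal CYP52 enzymes; what is new is its use as a preparative, single-isomer hydroxylation of linoleic acid. No ring is closed. The one new stereocentre (S at C17) is set by the active-site pocket, which must present the pro-S hydrogen of C17 to the oxo group; a CYP52 parent is chosen because natural members of that family are reported to give the S alcohol at the penultimate carbon of C18 acids. The step needs selectivity for C17 over C18, C16 and C15, over the weaker bis-allylic C11–H bonds and over epoxidation of the two Z alkenes. Nothing in the substrate secures this; it depends on a narrow channel that keeps C9–C13 away from the iron and lets only the ω-1 methylene reach it, to be obtained by screening and directed evolution.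

Step 2
Reactants: 2 (9Z,12Z,17S)-17-hydroxyoctadeca-9,12-dienoic acid
Product: 4 (9Z,12Z,17S)-17-[(tert-butyldimethylsilyl)oxy]octadeca-9,12-dienoic acid, via bis-silylated silyl ester 3 (not isolated)
Conditions: TBSCl, imidazole, DMF, rt; then K2CO3, MeOH/THF/H2O, rt; aq. citric acid to pH 4
Reagents that add atoms: tert-butyldimethylsilyl chloride, CC(C)(C)[Si](C)(C)Cl
Why: Imidazole-promoted silylation of both the secondary alcohol and the acid, followed by mild carbonate hydrolysis that should cleave only the labile silyl ester and leave the secondary silyl ether; the C17 stereocentre and the skipped diene are not involved.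

Step 3
Reactants: 4 (9Z,12Z,17S)-17-[(tert-butyldimethylsilyl)oxy]octadeca-9,12-dienoic acid; 5 N-hydroxyphthalimide
Product: 6 1,3-dioxoisoindolin-2-yl (9Z,12Z,17S)-17-[(tert-butyldimethylsilyl)oxy]octadeca-9,12-dienoate
Conditions: N,N'-diisopropylcarbodiimide, DMAP (cat.), CH2Cl2, 0 °C to rt
Reagents that add atoms: none
Why: Carbodiimide (Steglich-type) esterification of the acid with the acidic N–OH group of 5 should give the redox-active ester, with the silyl ether and the alkenes inert.

Step 4
Reactants: 7 5-bromoresorcinol (5-bromobenzene-1,3-diol)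
Product: 8 1-bromo-3,5-bis[(tert-butyldimethylsilyl)oxy]benzene
Conditions: TBSCl, imidazole, DMF, rt
Reagents that add atoms: tert-butyldimethylsilyl chloride, CC(C)(C)[Si](C)(C)Cl
Why: Standard imidazole-promoted O-silylation of both phenols, which leaves the aryl bromide untouched and masks the acidic OH groups before organometallic formation.

Step 5
Reactants: 6 1,3-dioxoisoindolin-2-yl (9Z,12Z,17S)-17-[(tert-butyldimethylsilyl)oxy]octadeca-9,12-dienoate; 8 1-bromo-3,5-bis[(tert-butyldimethylsilyl)oxy]benzene
Product: 11 1-[(8Z,11Z,16S)-16-[(tert-butyldimethylsilyl)oxy]heptadeca-8,11-dien-1-yl]-3,5-bis[(tert-butyldimethylsilyl)oxy]benzene, via arylmagnesium bromide 9 (not isolated), via diarylzinc 10 (not isolated)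
Conditions: 8, Mg turnings, LiCl, THF, rt; ZnCl2 (0.5 equiv per Grignard), THF, 0 °C to rt; then 6, Fe(acac)3 (cat.), 1,2-bis(diphenylphosphino)benzene (cat.), THF/toluene, rt; aq. NH4Cl
Reagents that add atoms: none
Why: Iron-catalysed decarboxylative Negishi-type arylation of a redox-active ester, in which a low-valent aryl-iron species transfers one electron to 6, the radical anion fragments to CO2, phthalimide anion and the primary C1' radical, and this radical is captured at iron and coupled with the aryl group; primary N-acyloxyphthalimides are within the known scope, the radical is too far from the C8'=C9' alkene to cyclise, and the C16' stereocentre is remote.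

Step 6
Reactants: 11 1-[(8Z,11Z,16S)-16-[(tert-butyldimethylsilyl)oxy]heptadeca-8,11-dien-1-yl]-3,5-bis[(tert-butyldimethylsilyl)oxy]benzene
Product: 12 Hansfordiol D, 5-[(8Z,11Z,16S)-16-hydroxyheptadeca-8,11-dien-1-yl]benzene-1,3-diol
Conditions: TBAF, AcOH, THF, 0 °C to rt, argon
Reagents that add atoms: none
Why: Fluoride-driven cleavage of the two aryl silyl ethers and the secondary alkyl silyl ether through pentacoordinate silicon, buffered with acetic acid so that the resorcinol is not held as a phenoxide; the stereocentre and both Z alkenes should be unaffected.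

**Compound list**

1 | linoleic acid, (9Z,12Z)-octadeca-9,12-dienoic acid | CCCCC/C=C\C/C=C\CCCCCCCC(=O)O | starting material
2 | (9Z,12Z,17S)-17-hydroxyoctadeca-9,12-dienoic acid | C[C@H](O)CCC/C=C\C/C=C\CCCCCCCC(=O)O | intermediate
3 | tert-butyldimethylsilyl (9Z,12Z,17S)-17-[(tert-butyldimethylsilyl)oxy]octadeca-9,12-dienoate | C[C@H](O[Si](C)(C)C(C)(C)C)CCC/C=C\C/C=C\CCCCCCCC(=O)O[Si](C)(C)C(C)(C)C | intermediate
4 | (9Z,12Z,17S)-17-[(tert-butyldimethylsilyl)oxy]octadeca-9,12-dienoic acid | C[C@H](O[Si](C)(C)C(C)(C)C)CCC/C=C\C/C=C\CCCCCCCC(=O)O | intermediate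
5 | N-hydroxyphthalimide | ON1C(=O)c2ccccc2C1=O | starting material
6 | 1,3-dioxoisoindolin-2-yl (9Z,12Z,17S)-17-[(tert-butyldimethylsilyl)oxy]octadeca-9,12-dienoate | C[C@H](O[Si](C)(C)C(C)(C)C)CCC/C=C\C/C=C\CCCCCCCC(=O)ON1C(=O)c2ccccc2C1=O | intermediate
7 | 5-bromoresorcinol | Oc1cc(O)cc(Br)c1 | starting material
8 | 1-bromo-3,5-bis[(tert-butyldimethylsilyl)oxy]benzene | CC(C)(C)[Si](C)(C)Oc1cc(Br)cc(O[Si](C)(C)C(C)(C)C)c1 | intermediate
9 | {3,5-bis[(tert-butyldimethylsilyl)oxy]phenyl}magnesium bromide | CC(C)(C)[Si](C)(C)Oc1cc([Mg]Br)cc(O[Si](C)(C)C(C)(C)C)c1 | intermediate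
10 | bis{3,5-bis[(tert-butyldimethylsilyl)oxy]phenyl}zinc | CC(C)(C)[Si](C)(C)Oc1cc([Zn]c2cc(O[Si](C)(C)C(C)(C)C)cc(O[Si](C)(C)C(C)(C)C)c2)cc(O[Si](C)(C)C(C)(C)C)c1 | intermediate
11 | 1-[(8Z,11Z,16S)-16-[(tert-butyldimethylsilyl)oxy]heptadeca-8,11-dien-1-yl]-3,5-bis[(tert-butyldimethylsilyl)oxy]benzene | C[C@H](O[Si](C)(C)C(C)(C)C)CCC/C=C\C/C=C\CCCCCCCc1cc(O[Si](C)(C)C(C)(C)C)cc(O[Si](C)(C)C(C)(C)C)c1 | intermediate
12 | Hansfordiol D, 5-[(8Z,11Z,16S)-16-hydroxyheptadeca-8,11-dien-1-yl]benzene-1,3-diol | C[C@H](O)CCC/C=C\C/C=C\CCCCCCCc1cc(O)cc(O)c1 | target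

**Step count**

Total steps: 6. Longest linear sequence: 5 steps (steps 1, 2, 3, 5 and 6 from linoleic acid 1); step 4 is the one-step aryl branch.

**Steps most likely to fail**

Step 1 (key step). What may go wrong: the oxidant is delivered to C18, C16 or C15, to the bis-allylic C11 or to an alkene instead of C17; the pocket does not discriminate the two C17 hydrogens well enough; or turnover stalls through uncoupling and substrate autoxidation.

Fallback (known chemistry, no C–H oxidation): the silylated acid 4 is assembled from small pieces by the skipped-diyne route. It cannot set out from a compound of the route, because step 1 is the first step and 1 carries no oxygen at C17. It starts from purchased (S)-propylene oxide (C[C@H]1CO1), 4-bromo-1-(trimethylsilyl)but-1-yne (C[Si](C)(C)C#CCCBr) and methyl dec-9-ynoate (C#CCCCCCCCC(=O)OC), and it comes back to the route at compound 4.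

- The bromide is converted with Mg in THF into [4-(trimethylsilyl)but-3-yn-1-yl]magnesium bromide F1.
- F1 opens (S)-propylene oxide at its CH2 carbon under CuI catalysis (THF, −30 °C) to give (2S)-7-(trimethylsilyl)hept-6-yn-2-ol F2, with the stereocentre untouched.
- TBSCl/imidazole gives tert-butyldimethyl{[(2S)-7-(trimethylsilyl)hept-6-yn-2-yl]oxy}silane F3, and K2CO3 in MeOH removes the C-silyl group to give tert-butyl[(2S)-hept-6-yn-2-yloxy]dimethylsilane F4.
- Deprotonation with n-BuLi and addition to paraformaldehyde gives (7S)-7-[(tert-butyldimethylsilyl)oxy]oct-2-yn-1-ol F5, which CBr4/PPh3 converts into {[(2S)-8-bromooct-6-yn-2-yl]oxy}(tert-butyl)dimethylsilane F6.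
- Copper-mediated propargylation of methyl dec-9-ynoate with F6 (CuI, NaI, Cs2CO3, DMF, rt) gives methyl (17S)-17-[(tert-butyldimethylsilyl)oxy]octadeca-9,12-diynoate F7.
- Semihydrogenation over Ni2B formed from Ni(OAc)2·4H2O and NaBH4 (ethylenediamine, H2, EtOH) gives methyl (9Z,12Z,17S)-17-[(tert-butyldimethylsilyl)oxy]octadeca-9,12-dienoate F8, both Z alkenes arising from syn addition of H2.
- LiOH in THF/MeOH/H2O then gives acid 4, and steps 3, 5 and 6 follow unchanged.

Step 5. What may go wrong: Grignard formation or transmetalation to zinc is incomplete; the aryl-iron species acylates the ester instead of transferring an electron; the C1' radical is reduced or dimerises before capture; or iron hydride species move the skipped Z alkenes into conjugation.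

Fallback: the carboxyl carbon is removed first and the aryl–alkyl bond is then made by a copper-catalysed alkylation. It sets out from acid 4 (and uses Grignard reagent 9 made from 8) and comes back at compound 11.

- Acid 4 is esterified with 2-mercaptopyridine N-oxide (DCC, DMAP cat., CH2Cl2, dark) to the Barton ester 2-thioxopyridin-1(2H)-yl (9Z,12Z,17S)-17-[(tert-butyldimethylsilyl)oxy]octadeca-9,12-dienoate F9.
- F9 is irradiated with visible light in the presence of iodoform (toluene, rt) to give, by Barton iododecarboxylation, tert-butyl{[(2S,6Z,9Z)-17-iodoheptadeca-6,9-dien-2-yl]oxy}dimethylsilane F10.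
- Kumada-type coupling of F10 with Grignard reagent 9 (Li2CuCl4 cat., THF, −10 to 0 °C) gives 11.

Step 6. What may go wrong: the hindered secondary silyl ether is cleaved much more slowly than the two aryl silyl ethers, so that the free resorcinol and the skipped diene stand for a long time in a fluoride medium and are lost to autoxidation, or partly desilylated material persists.

Fallback: two selective cleavages in place of one global cleavage. It sets out from 11 and comes back at target 12.

- Camphorsulfonic acid (cat.) in MeOH/CH2Cl2 at 0 °C to rt methanolyses the alkyl silyl ether while the more acid-stable aryl silyl ethers stay, giving (2S,6Z,9Z)-17-{3,5-bis[(tert-butyldimethylsilyl)oxy]phenyl}heptadeca-6,9-dien-2-ol F11.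
- KHF2 in MeOH at rt, a near-neutral reagent selective for phenolic silyl ethers, then gives 12.

**Further compounds**

F1 | step 1 | [4-(trimethylsilyl)but-3-yn-1-yl]magnesium bromide | C[Si](C)(C)C#CCC[Mg]Br
F2 | step 1 | (2S)-7-(trimethylsilyl)hept-6-yn-2-ol | C[C@H](O)CCCC#C[Si](C)(C)C
F3 | step 1 | tert-butyldimethyl{[(2S)-7-(trimethylsilyl)hept-6-yn-2-yl]oxy}silane | C[C@H](O[Si](C)(C)C(C)(C)C)CCCC#C[Si](C)(C)C
F4 | step 1 | tert-butyl[(2S)-hept-6-yn-2-yloxy]dimethylsilane | C[C@H](O[Si](C)(C)C(C)(C)C)CCCC#C
F5 | step 1 | (7S)-7-[(tert-butyldimethylsilyl)oxy]oct-2-yn-1-ol | C[C@H](O[Si](C)(C)C(C)(C)C)CCCC#CCO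
F6 | step 1 | {[(2S)-8-bromooct-6-yn-2-yl]oxy}(tert-butyl)dimethylsilane | C[C@H](O[Si](C)(C)C(C)(C)C)CCCC#CCBr
F7 | step 1 | methyl (17S)-17-[(tert-butyldimethylsilyl)oxy]octadeca-9,12-diynoate | C[C@H](O[Si](C)(C)C(C)(C)C)CCCC#CCC#CCCCCCCCC(=O)OC
F8 | step 1 | methyl (9Z,12Z,17S)-17-[(tert-butyldimethylsilyl)oxy]octadeca-9,12-dienoate | C[C@H](O[Si](C)(C)C(C)(C)C)CCC/C=C\C/C=C\CCCCCCCC(=O)OC
F9 | step 5 | 2-thioxopyridin-1(2H)-yl (9Z,12Z,17S)-17-[(tert-butyldimethylsilyl)oxy]octadeca-9,12-dienoate | C[C@H](O[Si](C)(C)C(C)(C)C)CCC/C=C\C/C=C\CCCCCCCC(=O)On1ccccc1=S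
F10 | step 5 | tert-butyl{[(2S,6Z,9Z)-17-iodoheptadeca-6,9-dien-2-yl]oxy}dimethylsilane | C[C@H](O[Si](C)(C)C(C)(C)C)CCC/C=C\C/C=C\CCCCCCCI
F11 | step 6 | (2S,6Z,9Z)-17-{3,5-bis[(tert-butyldimethylsilyl)oxy]phenyl}heptadeca-6,9-dien-2-ol | C[C@H](O)CCC/C=C\C/C=C\CCCCCCCc1cc(O[Si](C)(C)C(C)(C)C)cc(O[Si](C)(C)C(C)(C)C)c1
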